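The tetrahydrofuran (ring atoms O1, C2 bearing the guaiacyl group, C3 bearing methyl, C4 bearing the syringylmethyl carbon C7, and C5) is traced back to a γ-butyrolactone with its carbonyl at C2. Carbons C5, C4 and C7 map onto the three carbons of (R)-epichlorohydrin, whose stereocentre becomes C4, and C3 is the enolisable carbon next to the lactone carbonyl. The key step exploits both: an arylcopper species from the O-benzyl syringyl Grignard reagent opens the cyclopropane-fused lactone ester at its CH2 carbon (C7–aryl bond) and the liberated enolate is methylated in the same flask (C3–CH3 bond). Decarboxylation, aryllithium addition at C2, silane reduction and debenzylation then give the all-trans (2R,3R,4R) target.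

Key step: step 4

Assumption: 17 is written as the cyclic hemiketal (both C2 anomers). It is expected to equilibrate with its open-chain γ-hydroxy aryl ketone, and either form leads to oxocarbenium ion 18 in step 8. The ring numbering O1, C2 (aryl), C3 (methyl), C4 (arylmethyl through C7), C5 is used throughout.

Step 1
Reactants: 1 (R)-epichlorohydrin; 2 dimethyl malonate
Product: 6 methyl (1S,5R)-2-oxo-3-oxabicyclo[3.1.0]hexane-1-carboxylate, via chlorohydrin alkoxide 3 (not isolated), via epoxymalonate 4 (not isolated), via cyclopropylmethanol diester 5 (not isolated)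
Conditions: NaOMe, MeOH, rt then reflux
Reagents that add atoms: none
Why: Tandem epoxide opening, epoxide re-formation, 3-exo-tet cyclopropanation and lactonisation: the malonate anion opens the oxirane of 1 at its CH2 terminus, alkoxide 3 displaces chloride to give epoxide 4, the malonate carbanion attacks the oxirane CH carbon with inversion to give 5, and its alkoxide lactonises onto the cis ester, so that the single inversion at the epichlorohydrin stereocentre fixes the (1S,5R) configuration of the necessarily cis-fused bicycle.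

Step 2
Reactants: 7 4-bromo-2,6-dimethoxyphenol
Product: 8 2-(benzyloxy)-5-bromo-1,3-dimethoxybenzene
Conditions: BnBr, K2CO3, DMF, 60 °C
Reagents that add atoms: benzyl bromide, BrCc1ccccc1
Why: Williamson ether synthesis in which the phenoxide of 7 displaces bromide from benzyl bromide, the aryl bromide and the methyl ethers being inert to carbonate base.

Step 3
Reactants: 8 2-(benzyloxy)-5-bromo-1,3-dimethoxybenzene
Product: 9 [4-(benzyloxy)-3,5-dimethoxyphenyl]magnesium bromide (used as a THF solution)
Conditions: Mg turnings, I2 (cat.), THF, reflux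
Reagents that add atoms: magnesium, [Mg]
Why: Grignard formation by insertion of magnesium into the aryl C–Br bond, which the benzyl and methyl aryl ethers tolerate.

Step 4
Reactants: 6 methyl (1S,5R)-2-oxo-3-oxabicyclo[3.1.0]hexane-1-carboxylate; 9 [4-(benzyloxy)-3,5-dimethoxyphenyl]magnesium bromide
Product: 11 methyl (3R,4R)-4-[4-(benzyloxy)-3,5-dimethoxybenzyl]-3-methyl-2-oxotetrahydrofuran-3-carboxylate, via bromomagnesium lactone enolate 10 (not isolated)
Conditions: CuI (20 mol %), THF, −40 → −10 °C; then MeI (excess), DMPU, −10 °C → rt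
Reagents that add atoms: iodomethane, CI
Why: Transmetalation of 9 with CuI gives an arylcopper species that attacks the unsubstituted cyclopropane carbon of 6 (the future C7) in an SN2-like homoconjugate addition, cleaving the bond from that carbon to the doubly activated ring-fusion carbon and releasing the chelated bromomagnesium lactone–ester enolate 10, which MeI C-methylates once DMPU has loosened the chelate. The closest known reaction types are the copper-catalysed opening of 2-oxo-3-oxabicyclo[3.1.0]hexane-1-carboxylates by aryl Grignard reagents to β-arylmethyl lactones and the tandem cuprate addition–enolate alkylation. No ring is closed; the temporary three-membered ring is cleaved and the five-membered lactone is kept. The new quaternary stereocentre C3 is set by approach of MeI to the planar enolate on the face anti to the C4 arylmethyl group (methyl trans to that group, 3R), while C4 keeps the configuration bought with (R)-epichlorohydrin because no bond to it is broken. The step needs attack at the cyclopropane CH2 in preference to the ring-fusion CH and to the two carbonyl groups, which the primary, unhindered character of that carbon, the soft copper nucleophile and the low temperature should secure. Since C3 is re-equilibrated after decarboxylation in step 5, imperfect facial selectivity in the methylation is of no consequence for the target.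

Step 5
Reactants: 11 methyl (3R,4R)-4-[4-(benzyloxy)-3,5-dimethoxybenzyl]-3-methyl-2-oxotetrahydrofuran-3-carboxylate
Product: 13 (3R,4R)-4-[4-(benzyloxy)-3,5-dimethoxybenzyl]-3-methyldihydrofuran-2(3H)-one, via cis-lactone epimer 12 (not isolated)
Conditions: LiCl, H2O, DMSO, 150 °C; then DBU (cat.), toluene, 80 °C
Reagents that add atoms: none
Why: Krapcho dealkoxycarbonylation (chloride attacks the ester methyl group, the carboxylate loses CO2 and the lactone enolate is protonated to a mixture of 12 and 13) followed by base-mediated epimerisation at C3, which funnels 12 into the thermodynamically preferred 3,4-trans lactone 13 and so sets C3 as R under thermodynamic control while C4 is untouched.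

Step 6
Reactants: 14 4-bromo-2-methoxyphenol
Product: 15 1-(benzyloxy)-4-bromo-2-methoxybenzene
Conditions: BnBr, K2CO3, acetone, reflux
Reagents that add atoms: benzyl bromide, BrCc1ccccc1
Why: Williamson ether synthesis of the phenoxide with benzyl bromide, the aryl bromide being inert.

Step 7
Reactants: 15 1-(benzyloxy)-4-bromo-2-methoxybenzene; 13 (3R,4R)-4-[4-(benzyloxy)-3,5-dimethoxybenzyl]-3-methyldihydrofuran-2(3H)-one
Product: 17 (3R,4R)-2-[4-(benzyloxy)-3-methoxyphenyl]-4-[4-(benzyloxy)-3,5-dimethoxybenzyl]-3-methyltetrahydrofuran-2-ol (anomeric mixture, used crude), via aryllithium 16 (not isolated)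
Conditions: n-BuLi, THF, −78 °C; then 13, −78 °C; aq NH4Cl at −78 °C
Reagents that add atoms: none
Why: Bromine–lithium exchange gives aryllithium 16, which adds once to the lactone carbonyl (nucleophilic acyl addition) because the tetrahedral lithium hemiketal alkoxide persists at −78 °C until the cold quench, and C3 and C4 are not touched.

Step 8
Reactants: 17 (3R,4R)-2-[4-(benzyloxy)-3-methoxyphenyl]-4-[4-(benzyloxy)-3,5-dimethoxybenzyl]-3-methyltetrahydrofuran-2-ol
Product: 19 (2R,3R,4R)-2-[4-(benzyloxy)-3-methoxyphenyl]-4-[4-(benzyloxy)-3,5-dimethoxybenzyl]-3-methyltetrahydrofuran, via oxocarbenium ion 18 (not isolated)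
Conditions: Et3SiH, BF3·OEt2, CH2Cl2, −78 → −20 °C
Reagents that add atoms: none
Why: BF3·OEt2 ionises the hemiketal (or closes the hydroxy ketone) to the 2-aryl oxocarbenium ion 18, which Et3SiH reduces (reductive deoxygenation of a lactol, an ionic hydrogenation); hydride is expected to enter the envelope that holds the C3 methyl and C4 arylmethyl groups pseudoequatorial from its inside face, that is cis to the C3 methyl, so that the aryl group ends trans to methyl (2R), which is also the more stable all-trans arrangement toward which any C2 epimer can drift by reversible benzylic ionisation under the same Lewis acid.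

Step 9
Reactants: 19 (2R,3R,4R)-2-[4-(benzyloxy)-3-methoxyphenyl]-4-[4-(benzyloxy)-3,5-dimethoxybenzyl]-3-methyltetrahydrofuran
Product: 20 4-{[(3R,4R,5R)-5-(4-hydroxy-3-methoxyphenyl)-4-methyltetrahydrofuran-3-yl]methyl}-2,6-dimethoxyphenol
Conditions: H2 (1 atm), Pd/C, EtOAc–MeOH, rt
Reagents that add atoms: none
Why: Hydrogenolysis of the two aryl benzyl ethers over Pd/C, expected to be much faster than cleavage of the cyclic benzylic C2–O1 bond at ambient pressure and temperature, so that the ring, the methyl ethers and all three stereocentres survive.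

Compound list
1 | (R)-epichlorohydrin, (2R)-2-(chloromethyl)oxirane | ClC[C@H]1CO1 | starting material
2 | dimethyl malonate | COC(=O)CC(=O)OC | starting material
3 | dimethyl 2-[(2R)-3-chloro-2-hydroxypropyl]propanedioate (sodium alkoxide in the flask, not isolated) | COC(=O)C(C(=O)OC)C[C@@H](O)CCl | intermediate
4 | dimethyl 2-{[(2R)-oxiran-2-yl]methyl}propanedioate (not isolated) | COC(=O)C(C(=O)OC)C[C@@H]1CO1 | intermediate
5 | dimethyl (2R)-2-(hydroxymethyl)cyclopropane-1,1-dicarboxylate (alkoxide in the flask, not isolated) | COC(=O)C1(C(=O)OC)C[C@H]1CO | intermediate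
6 | methyl (1S,5R)-2-oxo-3-oxabicyclo[3.1.0]hexane-1-carboxylate | COC(=O)[C@]12C[C@H]1COC2=O | intermediate
7 | 4-bromo-2,6-dimethoxyphenol | COc1cc(Br)cc(OC)c1O | starting material
8 | 2-(benzyloxy)-5-bromo-1,3-dimethoxybenzene | COc1cc(Br)cc(OC)c1OCc1ccccc1 | intermediate
9 | [4-(benzyloxy)-3,5-dimethoxyphenyl]magnesium bromide | COc1cc([Mg]Br)cc(OC)c1OCc1ccccc1 | intermediate
10 | bromomagnesium enolate of methyl (4R)-4-[4-(benzyloxy)-3,5-dimethoxybenzyl]-2-oxotetrahydrofuran-3-carboxylate (not isolated) | COC(=O)C1=C(O[Mg]Br)OC[C@@H]1Cc1cc(OC)c(OCc2ccccc2)c(OC)c1 | intermediate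
11 | methyl (3R,4R)-4-[4-(benzyloxy)-3,5-dimethoxybenzyl]-3-methyl-2-oxotetrahydrofuran-3-carboxylate | O=C1OC[C@H](Cc2cc(OC)c(OCc3ccccc3)c(OC)c2)[C@]1(C)C(=O)OC | intermediate
12 | (3S,4R)-4-[4-(benzyloxy)-3,5-dimethoxybenzyl]-3-methyldihydrofuran-2(3H)-one, the 3,4-cis epimer (not isolated) | O=C1OC[C@H](Cc2cc(OC)c(OCc3ccccc3)c(OC)c2)[C@@H]1C | intermediate
13 | (3R,4R)-4-[4-(benzyloxy)-3,5-dimethoxybenzyl]-3-methyldihydrofuran-2(3H)-one, the 3,4-trans lactone | O=C1OC[C@H](Cc2cc(OC)c(OCc3ccccc3)c(OC)c2)[C@H]1C | intermediate
14 | 4-bromo-2-methoxyphenol | COc1cc(Br)ccc1O | starting material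
15 | 1-(benzyloxy)-4-bromo-2-methoxybenzene | COc1cc(Br)ccc1OCc1ccccc1 | intermediate
16 | [4-(benzyloxy)-3-methoxyphenyl]lithium (not isolated) | COc1cc([Li])ccc1OCc1ccccc1 | intermediate
17 | (3R,4R)-2-[4-(benzyloxy)-3-methoxyphenyl]-4-[4-(benzyloxy)-3,5-dimethoxybenzyl]-3-methyltetrahydrofuran-2-ol (C2 anomers, in equilibrium with the open hydroxy ketone) | COc1cc(C2(O)OC[C@H](Cc3cc(OC)c(OCc4ccccc4)c(OC)c3)[C@H]2C)ccc1OCc1ccccc1 | intermediate
18 | (3R,4R)-2-[4-(benzyloxy)-3-methoxyphenyl]-4-[4-(benzyloxy)-3,5-dimethoxybenzyl]-3-methyl-4,5-dihydro-3H-furan-1-ium, the 2-aryl oxocarbenium ion (not isolated) | COc1cc(C2=[O+]C[C@H](Cc3cc(OC)c(OCc4ccccc4)c(OC)c3)[C@H]2C)ccc1OCc1ccccc1 | intermediate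
19 | (2R,3R,4R)-2-[4-(benzyloxy)-3-methoxyphenyl]-4-[4-(benzyloxy)-3,5-dimethoxybenzyl]-3-methyltetrahydrofuran | COc1cc([C@@H]2OC[C@H](Cc3cc(OC)c(OCc4ccccc4)c(OC)c3)[C@H]2C)ccc1OCc1ccccc1 | intermediate
20 | 4-{[(3R,4R,5R)-5-(4-hydroxy-3-methoxyphenyl)-4-methyltetrahydrofuran-3-yl]methyl}-2,6-dimethoxyphenol, that is (2R,3R,4R) in the ring numbering used here, all vicinal substituents trans | COc1cc([C@@H]2OC[C@H](Cc3cc(OC)c(O)c(OC)c3)[C@H]2C)ccc1O | target

Total step count: 9.
Longest linear sequence: 7 steps (steps 2, 3, 4, 5, 7, 8, 9, from 4-bromo-2,6-dimethoxyphenol 7).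

Steps most likely to fail

Step 4. The chelated bromomagnesium enolate 10 may resist C-methylation and simply be protonated on work-up. Warming for the alkylation may also let surplus Grignard reagent add to a carbonyl group. The fallback separates the two bond formations and sets out from 6 and 9. The CuI-catalysed opening is run alone and 10 is quenched cold with aqueous NH4Cl to give methyl (3S,4R)-4-[4-(benzyloxy)-3,5-dimethoxybenzyl]-2-oxotetrahydrofuran-3-carboxylate F1. Krapcho decarboxylation (LiCl, H2O, DMSO, 150 °C) then gives (4R)-4-[4-(benzyloxy)-3,5-dimethoxybenzyl]dihydrofuran-2(3H)-one F2. Deprotonation with LiN(SiMe3)2 in THF at −78 °C gives lithium (4R)-4-[4-(benzyloxy)-3,5-dimethoxybenzyl]-4,5-dihydrofuran-2-olate F3, which MeI should alkylate anti to the C4 substituent. The fallback comes back to the route at 13, bypassing 11, 12 and step 5.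

Step 8. Hydride delivery to oxocarbenium ion 18 may show poor facial selectivity. A second ionisation of the benzylic C2–O1 bond of the product may also occur, leading to ring-opening over-reduction or to Friedel–Crafts closure onto the electron-rich syringyl ring. The fallback forms the C2–O1 bond instead of the C2–H bond at the stereo-determining stage and sets out from 17. NaBH4 (MeOH–THF, 0 °C) should reduce the open-chain keto tautomer to (2R,3R)-1-[4-(benzyloxy)-3-methoxyphenyl]-3-[4-(benzyloxy)-3,5-dimethoxybenzyl]-2-methylbutane-1,4-diol F7 as a mixture of C1 epimers. A catalytic amount of camphorsulfonic acid (CH2Cl2, 0 °C, short contact) then ionises the para-alkoxybenzylic alcohol, and the primary hydroxyl captures the cation in a stereoconvergent cyclodehydration expected to favour the 2,3-trans ring. No silane is present, so over-reduction is excluded. The fallback comes back to the route at 19.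

Step 7. Aryllithium 16 may deprotonate lactone 13 at C3 instead of adding (13 is then recovered). Premature collapse of the tetrahedral alkoxide may also allow a second addition to the ring-opened ketone. The fallback replaces the lactone by a Weinreb amide as the acyl electrophile and sets out from 13. Aminolysis with N,O-dimethylhydroxylamine hydrochloride and AlMe3 (CH2Cl2, 0 °C → rt) gives (2R,3R)-3-[4-(benzyloxy)-3,5-dimethoxybenzyl]-4-hydroxy-N-methoxy-N,2-dimethylbutanamide F4. Silylation (TBSCl, imidazole, DMF) gives (2R,3R)-3-[4-(benzyloxy)-3,5-dimethoxybenzyl]-4-[(tert-butyldimethylsilyl)oxy]-N-methoxy-N,2-dimethylbutanamide F5. Addition of 16 (from 15 and n-BuLi, THF, −78 °C) stops at the chelated adduct and, after quenching, gives (2R,3R)-1-[4-(benzyloxy)-3-methoxyphenyl]-3-[4-(benzyloxy)-3,5-dimethoxybenzyl]-4-[(tert-butyldimethylsilyl)oxy]-2-methylbutan-1-one F6. Bu4NF in THF removes the silyl group and the hydroxy ketone closes to the hemiketal. The fallback comes back to the route at 17.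

Further compounds
F1 | step 4 | methyl (3S,4R)-4-[4-(benzyloxy)-3,5-dimethoxybenzyl]-2-oxotetrahydrofuran-3-carboxylate | O=C1OC[C@H](Cc2cc(OC)c(OCc3ccccc3)c(OC)c2)[C@H]1C(=O)OC
F2 | step 4 | (4R)-4-[4-(benzyloxy)-3,5-dimethoxybenzyl]dihydrofuran-2(3H)-one | O=C1C[C@@H](Cc2cc(OC)c(OCc3ccccc3)c(OC)c2)CO1
F3 | step 4 | lithium (4R)-4-[4-(benzyloxy)-3,5-dimethoxybenzyl]-4,5-dihydrofuran-2-olate | [Li]OC1=C[C@@H](Cc2cc(OC)c(OCc3ccccc3)c(OC)c2)CO1
F4 | step 7 | (2R,3R)-3-[4-(benzyloxy)-3,5-dimethoxybenzyl]-4-hydroxy-N-methoxy-N,2-dimethylbutanamide | CON(C)C(=O)[C@H](C)[C@H](CO)Cc1cc(OC)c(OCc2ccccc2)c(OC)c1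
F5 | step 7 | (2R,3R)-3-[4-(benzyloxy)-3,5-dimethoxybenzyl]-4-[(tert-butyldimethylsilyl)oxy]-N-methoxy-N,2-dimethylbutanamide | CON(C)C(=O)[C@H](C)[C@H](CO[Si](C)(C)C(C)(C)C)Cc1cc(OC)c(OCc2ccccc2)c(OC)c1
F6 | step 7 | (2R,3R)-1-[4-(benzyloxy)-3-methoxyphenyl]-3-[4-(benzyloxy)-3,5-dimethoxybenzyl]-4-[(tert-butyldimethylsilyl)oxy]-2-methylbutan-1-one | COc1cc(C(=O)[C@H](C)[C@H](CO[Si](C)(C)C(C)(C)C)Cc2cc(OC)c(OCc3ccccc3)c(OC)c2)ccc1OCc1ccccc1
F7 | step 8 | (2R,3R)-1-[4-(benzyloxy)-3-methoxyphenyl]-3-[4-(benzyloxy)-3,5-dimethoxybenzyl]-2-methylbutane-1,4-diol (C1 epimers) | COc1cc(C(O)[C@H](C)[C@H](CO)Cc2cc(OC)c(OCc3ccccc3)c(OC)c2)ccc1OCc1ccccc1
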